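**Retrosynthetic overview**
- Ring A is the 2-formylindole; rings B and C are the two indol-3-yl groups on the methine carbon attached to C3 of ring A.
- The strategy rests on the N1–C2(CHO)=C3(CH(indolyl)2) segment of the pyrrole ring of ring A. It maps onto a tertiary 1-(2-sulfonamidophenyl)prop-2-yn-1-ol: C3 is the carbinol carbon, C2 the internal alkyne carbon and the formyl carbon the terminal alkyne carbon.
- Last disconnections: removal of the N-tosyl group and both N-Boc groups, then N1–C2 by gold-catalysed aminocyclisation with iododeauration, 1,3-oxygen shift and loss of HI.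
- Earlier disconnections: C3–C(alkyne) by ethynyl addition to an aryl ketone, and the two methine–C3(indole) bonds by double Friedel–Crafts reaction of indole with (2-nitrophenyl)glyoxal, made from 2'-nitroacetophenone.
- Ring order: the benzo ring of ring A and rings B and C are bought; the pyrrole ring of ring A is the only ring built (step 7).

Key step: step 7

Remark: glyoxal 2 is drawn as the free aldehyde; its hydrate is in equilibrium with it and is assumed to react in the same way in step 2. Compounds 4, 10, 11 and 12 are racemic (one enantiomer drawn); the target has no stereocentre.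

**Route**

Step 1
Reactants: 1 2'-nitroacetophenone
Product: 2 (2-nitrophenyl)glyoxal
Conditions: SeO2 (1.3 equiv), 1,4-dioxane/H2O, reflux
Reagents that add atoms: selenium dioxide, O=[Se]=O
Why: Riley oxidation of the methyl group of an aryl methyl ketone to the 1,2-dicarbonyl compound, to which the nitroarene is inert.

Step 2
Reactants: 2 (2-nitrophenyl)glyoxal; 3 indole (2.2 equiv)
Product: 5 2,2-bis(1H-indol-3-yl)-1-(2-nitrophenyl)ethan-1-one, via 2-hydroxy-2-(indol-3-yl)-1-(2-nitrophenyl)ethanone 4 (not isolated)
Conditions: p-TsOH·H2O (10 mol %), MeCN, rt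
Reagents that add atoms: none
Why: Double Friedel–Crafts reaction at indole C3 (bis(indolyl)methane synthesis): the aldehyde carbon is far more electrophilic than the ketone, and carbinol 4 should ionise under acid to a 3-alkylideneindoleninium ion that takes up the second indole.

Step 3
Reactants: 5 2,2-bis(1H-indol-3-yl)-1-(2-nitrophenyl)ethan-1-one
Product: 6 2,2-bis(1-Boc-indol-3-yl)-1-(2-nitrophenyl)ethan-1-one
Conditions: Boc2O (2.5 equiv), DMAP (0.2 equiv), MeCN, rt
Reagents that add atoms: di-tert-butyl dicarbonate, CC(C)(C)OC(=O)OC(=O)OC(C)(C)C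
Why: DMAP-catalysed N-acylation of both indole N–H groups; DMAP is too weak a base to deprotonate the ketone α-methine.

Step 4
Reactants: 6 2,2-bis(1-Boc-indol-3-yl)-1-(2-nitrophenyl)ethan-1-one
Product: 7 1-(2-aminophenyl)-2,2-bis(1-Boc-indol-3-yl)ethan-1-one
Conditions: H2 (1 atm), 10% Pd/C, EtOAc, rt
Reagents that add atoms: none
Why: Catalytic hydrogenation of an aromatic nitro group to the aniline, which should be much faster than reduction of the hindered aryl ketone or of the N-acylindoles.

Step 5
Reactants: 7 1-(2-aminophenyl)-2,2-bis(1-Boc-indol-3-yl)ethan-1-one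
Product: 8 N-{2-[2,2-bis(1-Boc-indol-3-yl)acetyl]phenyl}-4-methylbenzenesulfonamide
Conditions: TsCl (1.5 equiv), pyridine, rt to 40 °C
Reagents that add atoms: 4-methylbenzenesulfonyl chloride, Cc1ccc(cc1)S(Cl)(=O)=O
Why: N-sulfonylation of an aniline with a sulfonyl chloride in pyridine, the standard way to make N-tosyl 2-aminoaryl ketones; a second sulfonylation is disfavoured at the hindered, acidic sulfonamide N–H.

Step 6
Reactants: 8 N-{2-[2,2-bis(1-Boc-indol-3-yl)acetyl]phenyl}-4-methylbenzenesulfonamide; 9 ethynylmagnesium bromide (5 equiv)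
Product: 10 N-{2-[1,1-bis(1-Boc-indol-3-yl)-2-hydroxybut-3-yn-2-yl]phenyl}-4-methylbenzenesulfonamide (racemic)
Conditions: anhydrous CeCl3 (5 equiv), THF, −78 to 0 °C; then pH 7 aqueous buffer
Reagents that add atoms: none
Why: 1,2-addition of an alkynyl Grignard/organocerium reagent to a ketone after the first equivalent has deprotonated the sulfonamide; CeCl3 suppresses enolisation at the α-methine, and the new carbinol stereocentre forms as a racemate that is erased in step 7.

Step 7
Reactants: 10 N-{2-[1,1-bis(1-Boc-indol-3-yl)-2-hydroxybut-3-yn-2-yl]phenyl}-4-methylbenzenesulfonamide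
Product: 13 3-[bis(1-Boc-indol-3-yl)methyl]-1-tosylindole-2-carbaldehyde, via (E)-2-(iodomethylidene)indolin-3-ol 11 (not isolated), via 2-[hydroxy(iodo)methyl]indole 12 (not isolated)
Conditions: Ph3PAuCl (5 mol %), AgOTf (5 mol %), NIS (2.2 equiv), acetone, rt, dark; then aq. Na2S2O3
Reagents that add atoms: none
Why: Ph3PAuOTf, formed from Ph3PAuCl and AgOTf, is a monovalent gold π-acid that activates the terminal alkyne; the ortho sulfonamide nitrogen adds anti to the internal alkyne carbon and NIS cleaves the vinyl–gold bond with retention to give the (E)-iodomethylidene indolinol 11. The tertiary C3–OH of 11 then ionises to an allyl cation whose charge sits at the CHI carbon of a now aromatic indole, oxygen (water or the returning hydroxyl) adds there to give iodohydrin 12, and 12 collapses to the aldehyde with loss of HI, which the second equivalent of NIS converts into I2 so that neither acid nor iodide builds up. This is the known gold/NIS cycloisomerisation of tertiary 1-(2-tosylaminophenyl)prop-2-yn-1-ols to 1-tosylindole-2-carbaldehydes, applied here to a bulkier carbinol substituent. The pyrrole ring of ring A is closed by N1–C2 bond formation in the 5-exo-dig mode, which the two-atom link between nitrogen and the alkyne favours over 6-endo-dig attack at the terminal carbon. No stereocentre is created: the carbinol centre of racemic 10 becomes sp2 C3 and the alkene geometry of 11 is lost on aromatisation. The step needs nitrogen to beat C2 of rings B and C as the nucleophile and NIS to spare those rings, both secured by the electron-withdrawing Boc groups, and it needs oxygen capture at the CHI terminus to outrun loss of the neighbouring methine proton, which the gain of indole aromaticity on capture favours.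

Step 8
Reactants: 13 3-[bis(1-Boc-indol-3-yl)methyl]-1-tosylindole-2-carbaldehyde
Product: 14 trisindolal, 3-[bis(1H-indol-3-yl)methyl]-1H-indole-2-carbaldehyde
Conditions: Cs2CO3 (4 equiv), THF/MeOH (2:1), rt to 50 °C
Reagents that add atoms: none
Why: Methoxide-mediated N-desulfonylation and carbamate methanolysis of N-acyl-type indoles, whose indolide leaving groups make all three groups base-labile (the 2-formyl group makes the ring A sulfonamide the most labile); the aldehyde cannot enolise.

**Compound list**
1 | 2'-nitroacetophenone, 1-(2-nitrophenyl)ethan-1-one | CC(=O)c1ccccc1[N+](=O)[O-] | starting material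
2 | (2-nitrophenyl)glyoxal, 2-(2-nitrophenyl)-2-oxoacetaldehyde | O=CC(=O)c1ccccc1[N+](=O)[O-] | intermediate
3 | indole | c1ccc2[nH]ccc2c1 | starting material
4 | 2-hydroxy-2-(1H-indol-3-yl)-1-(2-nitrophenyl)ethan-1-one (racemic, one enantiomer drawn; formed and consumed in step 2) | O=C(c1ccccc1[N+](=O)[O-])[C@H](O)c1c[nH]c2ccccc12 | intermediate
5 | 2,2-bis(1H-indol-3-yl)-1-(2-nitrophenyl)ethan-1-one | O=C(c1ccccc1[N+](=O)[O-])C(c1c[nH]c2ccccc12)c1c[nH]c2ccccc12 | intermediate
6 | 2,2-bis(1-Boc-indol-3-yl)-1-(2-nitrophenyl)ethan-1-one | O=C(c1ccccc1[N+](=O)[O-])C(c1cn(C(=O)OC(C)(C)C)c2ccccc12)c1cn(C(=O)OC(C)(C)C)c2ccccc12 | intermediate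
7 | 1-(2-aminophenyl)-2,2-bis(1-Boc-indol-3-yl)ethan-1-one | Nc1ccccc1C(=O)C(c1cn(C(=O)OC(C)(C)C)c2ccccc12)c1cn(C(=O)OC(C)(C)C)c2ccccc12 | intermediate
8 | N-{2-[2,2-bis(1-Boc-indol-3-yl)acetyl]phenyl}-4-methylbenzenesulfonamide | Cc1ccc(cc1)S(=O)(=O)Nc1ccccc1C(=O)C(c1cn(C(=O)OC(C)(C)C)c2ccccc12)c1cn(C(=O)OC(C)(C)C)c2ccccc12 | intermediate
9 | ethynylmagnesium bromide | C#C[Mg]Br | starting material
10 | N-{2-[1,1-bis(1-Boc-indol-3-yl)-2-hydroxybut-3-yn-2-yl]phenyl}-4-methylbenzenesulfonamide (racemic, one enantiomer drawn) | C#C[C@](O)(c1ccccc1NS(=O)(=O)c1ccc(C)cc1)C(c1cn(C(=O)OC(C)(C)C)c2ccccc12)c1cn(C(=O)OC(C)(C)C)c2ccccc12 | intermediate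
11 | 3-[bis(1-Boc-indol-3-yl)methyl]-2-[(E)-iodomethylidene]-1-tosylindolin-3-ol (racemic, one enantiomer drawn; formed and consumed in step 7) | I/C=C1/N(S(=O)(=O)c2ccc(C)cc2)c2ccccc2[C@]1(O)C(c1cn(C(=O)OC(C)(C)C)c2ccccc12)c1cn(C(=O)OC(C)(C)C)c2ccccc12 | intermediate
12 | {3-[bis(1-Boc-indol-3-yl)methyl]-1-tosylindol-2-yl}(iodo)methanol (racemic, one enantiomer drawn; formed and consumed in step 7) | O[C@@H](I)c1n(S(=O)(=O)c2ccc(C)cc2)c2ccccc2c1C(c1cn(C(=O)OC(C)(C)C)c2ccccc12)c1cn(C(=O)OC(C)(C)C)c2ccccc12 | intermediate
13 | 3-[bis(1-Boc-indol-3-yl)methyl]-1-tosylindole-2-carbaldehyde | Cc1ccc(cc1)S(=O)(=O)n1c(C=O)c(C(c2cn(C(=O)OC(C)(C)C)c3ccccc23)c2cn(C(=O)OC(C)(C)C)c3ccccc23)c2ccccc12 | intermediate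
14 | trisindolal, 3-[bis(1H-indol-3-yl)methyl]-1H-indole-2-carbaldehyde | O=Cc1[nH]c2ccccc2c1C(c1c[nH]c2ccccc12)c1c[nH]c2ccccc12 | target

**Step count and risks**

Total step count: 8. Longest linear sequence: 8 steps (1 to 14; fully linear).

Steps most likely to fail:

Step 7. The iodonium source and the HI/I2 it generates may iodinate or oxidise rings B and C or strip the Boc groups. The allyl cation may also lose the bis(indolyl)methine proton or suffer a 1,2-indolyl shift instead of capturing oxygen at the CHI terminus. Fallback, setting out from 10: the ring closure and the oxidation are separated and iodine is avoided. AgOAc (10 mol %) in MeCN at rt should effect the 5-exo-dig hydroamination of 10 to 3-[bis(1-Boc-indol-3-yl)methyl]-2-methylidene-1-tosylindolin-3-ol F1. PPTS in wet THF should then promote the 1,3-hydroxyl transposition to {3-[bis(1-Boc-indol-3-yl)methyl]-1-tosylindol-2-yl}methanol F2. Oxidation of this benzylic-type alcohol with MnO2 in CH2Cl2 returns to the route at 13.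

Step 6. The acetylide may act as a base (enolisation at the α-methine, giving back the ketone). Disproportionation of the ethynyl Grignard reagent to the bis-magnesium acetylide may lead to double addition. The reagent may also attack the carbamates. Fallback, setting out from 8: a silyl-capped acetylide is added and the alkyne is unmasked separately. Me3SiC≡CLi (from trimethylsilylacetylene and n-BuLi), transmetalated with anhydrous CeCl3 in THF at −78 °C, should add to 8 to give N-{2-[1,1-bis(1-Boc-indol-3-yl)-2-hydroxy-4-(trimethylsilyl)but-3-yn-2-yl]phenyl}-4-methylbenzenesulfonamide F3. Desilylation with TBAF buffered with AcOH in THF at 0 °C returns to the route at 10.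

Step 8. The methyl tosylate released on desulfonylation may N-methylate the freed, fairly acidic ring A nitrogen, and the three cleavages may run at unequal rates and leave partly protected material. Fallback, setting out from 13: the sulfonyl group is removed first with a sulfur nucleophile that gives no alkylating by-product. Lithium thioglycolate (HSCH2CO2H, LiOH, DMF, rt) should attack the sulfonyl sulfur of the activated ring A sulfonamide to give 3-[bis(1-Boc-indol-3-yl)methyl]-1H-indole-2-carbaldehyde F4. K2CO3 in MeOH at rt to 50 °C should then cleave the two carbamates and return to the route at 14.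

**Further compounds**
F1 | step 7 | 3-[bis(1-Boc-indol-3-yl)methyl]-2-methylidene-1-tosylindolin-3-ol (racemic, one enantiomer drawn) | C=C1N(S(=O)(=O)c2ccc(C)cc2)c2ccccc2[C@]1(O)C(c1cn(C(=O)OC(C)(C)C)c2ccccc12)c1cn(C(=O)OC(C)(C)C)c2ccccc12
F2 | step 7 | {3-[bis(1-Boc-indol-3-yl)methyl]-1-tosylindol-2-yl}methanol | OCc1n(S(=O)(=O)c2ccc(C)cc2)c2ccccc2c1C(c1cn(C(=O)OC(C)(C)C)c2ccccc12)c1cn(C(=O)OC(C)(C)C)c2ccccc12
F3 | step 6 | N-{2-[1,1-bis(1-Boc-indol-3-yl)-2-hydroxy-4-(trimethylsilyl)but-3-yn-2-yl]phenyl}-4-methylbenzenesulfonamide (racemic, one enantiomer drawn) | C[Si](C)(C)C#C[C@](O)(c1ccccc1NS(=O)(=O)c1ccc(C)cc1)C(c1cn(C(=O)OC(C)(C)C)c2ccccc12)c1cn(C(=O)OC(C)(C)C)c2ccccc12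
F4 | step 8 | 3-[bis(1-Boc-indol-3-yl)methyl]-1H-indole-2-carbaldehyde | O=Cc1[nH]c2ccccc2c1C(c1cn(C(=O)OC(C)(C)C)c2ccccc12)c1cn(C(=O)OC(C)(C)C)c2ccccc12
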